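**Retrosynthetic overview**

1. The C-8 prenyl group is removed last, back to a 5-O-prenyl ether (para-Claisen–Cope shift). The 5-OH/7-OMe pair goes back to a 5,7-dimethoxy ring A by demethylation chelated to the C-4 carbonyl.
2. Ring C is then opened at O-1–C-8a and at the carbonyl–aryl bond C-4–C-4a, giving 3,5-dimethoxybenzyne (ring A) and an (S)-β-hydroxy N-methoxy-N-methylamide that carries ring B, C-2, C-3 and C-4. In the forward sense the alkoxide adds to the aryne and the aryl anion closes ring C on the amide, C-4–C-4a being the ring-closing bond.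
3. Enabling feature: C-8a and C-4a are neighbours in ring A; C-8a holds the ring oxygen O-1 and C-4a lies between O-1 and the C-5 oxygen. The C-5 methoxy group of the aryne therefore steers the oxygen nucleophile to C-8a and leaves the carbanion on C-4a, at six-ring distance from C-4.
4. Ring order: rings A and B come from benzenoid starting materials; ring C is the only ring formed (step 6). C-2 is set earlier by asymmetric transfer hydrogenation and carried through with retention.

Key step: step 6

Remark: the SMILES is read as the (2S)-flavanone (5-OH, 7-OMe, 8-prenyl, 4'-OH); flavanone numbering is used, with primed positions for ring B.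

**Route**

Step 1
Reactants: 1 3,5-dimethoxyphenol
Product: 2 2-bromo-3,5-dimethoxyphenol
Conditions: NBS (1.0 equiv), i-Pr2NH (cat.), CH2Cl2, −78 °C to 0 °C
Reagents that add atoms: N-bromosuccinimide, O=C1CCC(=O)N1Br
Why: Amine-catalysed NBS bromination (electrophilic aromatic substitution through an N-bromoamine hydrogen-bonded to the phenol) should go ortho to the OH group, both ortho positions of 1 being equivalent, and any 4-bromo isomer is removable by chromatography.

Step 2
Reactants: 2 2-bromo-3,5-dimethoxyphenol
Product: 5 3,5-dimethoxy-2-(trimethylsilyl)phenyl trifluoromethanesulfonate, via aryl trimethylsilyl ether 3 (not isolated), via lithium silylphenoxide 4 (not isolated)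
Conditions: HMDS, THF, 70 °C, then evaporation; n-BuLi, THF, −100 °C to −78 °C; Tf2O, −100 °C to rt
Reagents that add atoms: hexamethyldisilazane, C[Si](C)(C)N[Si](C)(C)C; trifluoromethanesulfonic anhydride, O=S(=O)(OS(=O)(=O)C(F)(F)F)C(F)(F)F
Why: O-Silylation, bromine–lithium exchange and retro-Brook 1,3-O-to-C silyl migration should give the ortho-silyl phenoxide 4, which is triflated in the same flask, the standard entry to 2-(trimethylsilyl)aryl triflates.

Step 3
Reactants: 6 4'-(benzyloxy)acetophenone
Product: 7 ethyl 3-[4-(benzyloxy)phenyl]-3-oxopropanoate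
Conditions: NaH, (EtO)2CO, toluene, 110 °C; then aq. HCl, 0 °C
Reagents that add atoms: diethyl carbonate, CCOC(=O)OCC
Why: Crossed Claisen condensation of the ketone enolate with the non-enolizable carbonate, pulled forward by deprotonation of the β-keto ester formed.

Step 4
Reactants: 7 ethyl 3-[4-(benzyloxy)phenyl]-3-oxopropanoate
Product: 8 ethyl (S)-3-[4-(benzyloxy)phenyl]-3-hydroxypropanoate
Conditions: RuCl[(S,S)-TsDPEN](p-cymene) (1 mol %), HCO2H/Et3N 5:2, 40 °C
Reagents that add atoms: none
Why: Noyori–Ikariya asymmetric transfer hydrogenation, in which hydride and proton are delivered through the six-membered Ru–H/N–H transition state and the CH–π contact between the cymene ligand and the aryl group of 7 fixes the face, so that the (S,S)-ligand should give the S carbinol as it does with acetophenone (CH2CO2Et takes the place of CH3 without a change of priorities).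

Step 5
Reactants: 8 ethyl (S)-3-[4-(benzyloxy)phenyl]-3-hydroxypropanoate
Product: 9 (S)-3-[4-(benzyloxy)phenyl]-3-hydroxy-N-methoxy-N-methylpropanamide
Conditions: MeNH(OMe)·HCl, i-PrMgCl, THF, −20 °C to 0 °C
Reagents that add atoms: N,O-dimethylhydroxylamine hydrochloride, CNOC.Cl
Why: Ester aminolysis by the chloromagnesium amide of N,O-dimethylhydroxylamine (the standard ester to N-methoxy-N-methylamide exchange), in which the carbinol is only deprotonated and the stereocenter is not involved.

Step 6
Reactants: 9 (S)-3-[4-(benzyloxy)phenyl]-3-hydroxy-N-methoxy-N-methylpropanamide; 5 3,5-dimethoxy-2-(trimethylsilyl)phenyl trifluoromethanesulfonate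
Product: 14 (2S)-4'-(benzyloxy)-5,7-dimethoxyflavanone, via sodium alkoxide 10 (not isolated), via 3,5-dimethoxybenzyne 11 (not isolated), via aryl anion 12 (not isolated), via tetrahedral adduct 13 (not isolated)
Conditions: NaH (1.05 equiv), THF, 0 °C; then 5 (1.5 equiv), CsF, 18-crown-6, THF, 0 °C to rt; 1 M HCl, 0 °C
Reagents that add atoms: none
Why: Proposed new method: the sodium alkoxide 10 adds to aryne 11 at the carbon remote from the flanking methoxy group (the inductive polarization that governs 3-alkoxyarynes), which leaves the carbanion of 12 between the new ether oxygen and that methoxy group, and this 2,6-dioxygenated aryl anion attacks the N-methoxy-N-methylamide carbonyl to give the chelated adduct 13, which releases the ketone only on acidic quench. The closest known reaction type is the fluoride-induced annulation of 2-(trimethylsilyl)aryl triflates with salicylate esters to xanthones (aryne O-arylation, then intramolecular acyl substitution by the aryl anion); new here are the aliphatic secondary alkoxide and the enolizable acyl acceptor. Ring C is closed by a 6-exo-trig attack of the ring A carbanion on the amide carbonyl, so that the carbonyl–aryl bond C-4–C-4a is the ring-closing bond, the O-1–C-8a bond having formed just before in the same flask. No new stereocenter persists (the hemiaminal carbon of 13 collapses to the ketone), and C-2 should keep its S configuration because none of its bonds is broken. The step needs regioselective O-attack, acylation instead of protonation of the aryl anion, and freedom from retro-aldol cleavage and β-elimination; these should be secured by the methoxy group next to the aryne bond, by the aprotic medium with a pre-formed alkoxide, and by the amide, whose enolate is a poor leaving group and whose adduct 13 holds back both the enolizable ketone and any basic leaving group until work-up.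

Step 7
Reactants: 14 (2S)-4'-(benzyloxy)-5,7-dimethoxyflavanone
Product: 15 (2S)-5,4'-dihydroxy-7-methoxyflavanone (sakuranetin)
Conditions: BCl3, C6HMe5, CH2Cl2, −78 °C to 0 °C; then H2O
Reagents that add atoms: none
Why: Lewis-acid ether cleavage in which BCl3 bound between the C-4 carbonyl and the peri 5-methoxy oxygen should cleave only that methyl ether (the 7-methoxy group has no carbonyl neighbour) and also the benzyl ether, whose cation is taken up by pentamethylbenzene and so kept away from ring A.

Step 8
Reactants: 15 (2S)-5,4'-dihydroxy-7-methoxyflavanone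
Product: 16 (2S)-4'-(tert-butyldimethylsilyloxy)-5-hydroxy-7-methoxyflavanone
Conditions: TBSCl (1.05 equiv), imidazole, DMF, 0 °C
Reagents that add atoms: tert-butyldimethylsilyl chloride, CC(C)(C)[Si](C)(C)Cl
Why: Silylation of the free 4'-phenol, the 5-OH being hydrogen-bonded to the C-4 carbonyl and therefore unreactive toward one equivalent of TBSCl.

Step 9
Reactants: 16 (2S)-4'-(tert-butyldimethylsilyloxy)-5-hydroxy-7-methoxyflavanone
Product: 17 (2S)-4'-(tert-butyldimethylsilyloxy)-7-methoxy-5-(3-methylbut-2-enyloxy)flavanone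
Conditions: 3-methylbut-2-en-1-ol, PPh3, DIAD, THF, 0 °C to rt
Reagents that add atoms: 3-methylbut-2-en-1-ol, CC(C)=CCO
Why: Mitsunobu etherification of the chelated but sufficiently acidic 5-OH with the primary allylic alcohol under neutral conditions, which avoid the base-induced opening of ring C that would racemize C-2.

Step 10
Reactants: 17 (2S)-4'-(tert-butyldimethylsilyloxy)-7-methoxy-5-(3-methylbut-2-enyloxy)flavanone
Product: 20 (2S)-4'-(tert-butyldimethylsilyloxy)-5-hydroxy-7-methoxy-8-(3-methylbut-2-enyl)flavanone, via ortho-dienone 18 (not isolated), via para-dienone 19 (not isolated)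
Conditions: Eu(fod)3 (10 mol %), CHCl3, 60 °C
Reagents that add atoms: none
Why: Eu(fod)3-promoted aromatic Claisen rearrangement to C-6 (the only free ortho position), Cope shift of the 1,1-dimethylallyl group of dienone 18 to the para position C-8 and enolization of 19 (para-Claisen–Cope sequence), with the lanthanide chelated between the C-4 carbonyl and O-5 activating this ether alone and leaving C-2 untouched.

Step 11
Reactants: 20 (2S)-4'-(tert-butyldimethylsilyloxy)-5-hydroxy-7-methoxy-8-(3-methylbut-2-enyl)flavanone
Product: 21 Mundulea flavanone B, (2S)-5,4'-dihydroxy-7-methoxy-8-(3-methylbut-2-enyl)flavanone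
Conditions: HF·pyridine, THF/pyridine, 0 °C
Reagents that add atoms: none
Why: Fluoride cleavage of the aryl silyl ether in a weakly acidic medium, which keeps the 4'-phenol protonated and so avoids racemization through a quinone methide.

**Compound list**

1 | 3,5-dimethoxyphenol | COc1cc(O)cc(OC)c1 | starting material
2 | 2-bromo-3,5-dimethoxyphenol | COc1cc(O)c(Br)c(OC)c1 | intermediate
3 | (2-bromo-3,5-dimethoxyphenoxy)trimethylsilane | COc1cc(O[Si](C)(C)C)c(Br)c(OC)c1 | intermediate (not isolated)
4 | lithium 3,5-dimethoxy-2-(trimethylsilyl)phenoxide | COc1cc([O-])c([Si](C)(C)C)c(OC)c1.[Li+] | intermediate (not isolated)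
5 | 3,5-dimethoxy-2-(trimethylsilyl)phenyl trifluoromethanesulfonate | COc1cc(OS(=O)(=O)C(F)(F)F)c([Si](C)(C)C)c(OC)c1 | intermediate
6 | 4'-(benzyloxy)acetophenone | CC(=O)c1ccc(OCc2ccccc2)cc1 | starting material
7 | ethyl 3-[4-(benzyloxy)phenyl]-3-oxopropanoate | CCOC(=O)CC(=O)c1ccc(OCc2ccccc2)cc1 | intermediate
8 | ethyl (S)-3-[4-(benzyloxy)phenyl]-3-hydroxypropanoate | CCOC(=O)C[C@H](O)c1ccc(OCc2ccccc2)cc1 | intermediate
9 | (S)-3-[4-(benzyloxy)phenyl]-3-hydroxy-N-methoxy-N-methylpropanamide | CON(C)C(=O)C[C@H](O)c1ccc(OCc2ccccc2)cc1 | intermediate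
10 | sodium alkoxide of 9 | CON(C)C(=O)C[C@H]([O-])c1ccc(OCc2ccccc2)cc1.[Na+] | intermediate (not isolated)
11 | 3,5-dimethoxybenzyne | COC1=CC(OC)=CC#C1 | intermediate (not isolated)
12 | sodium 2-aryloxy-4,6-dimethoxyphenyl anion (O-arylated 9, carbanion between the ether oxygen and a methoxy group) | COc1cc(OC)[c-]c(c1)O[C@H](c1ccc(OCc2ccccc2)cc1)CC(=O)N(C)OC.[Na+] | intermediate (not isolated)
13 | sodium salt of the cyclized N-methoxy-N-methyl hemiaminal (tetrahedral adduct at C-4, 2S) | COc1cc(OC)c2c(c1)O[C@H](c1ccc(OCc3ccccc3)cc1)CC2([O-])N(C)OC.[Na+] | intermediate (not isolated)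
14 | (2S)-2-[4-(benzyloxy)phenyl]-5,7-dimethoxychroman-4-one | COc1cc(OC)c2c(c1)O[C@H](c1ccc(OCc3ccccc3)cc1)CC2=O | intermediate
15 | (2S)-5-hydroxy-2-(4-hydroxyphenyl)-7-methoxychroman-4-one (sakuranetin) | COc1cc(O)c2c(c1)O[C@H](c1ccc(O)cc1)CC2=O | intermediate
16 | (2S)-2-[4-(tert-butyldimethylsilyloxy)phenyl]-5-hydroxy-7-methoxychroman-4-one | COc1cc(O)c2c(c1)O[C@H](c1ccc(O[Si](C)(C)C(C)(C)C)cc1)CC2=O | intermediate
17 | (2S)-2-[4-(tert-butyldimethylsilyloxy)phenyl]-7-methoxy-5-(3-methylbut-2-enyloxy)chroman-4-one | COc1cc(OCC=C(C)C)c2c(c1)O[C@H](c1ccc(O[Si](C)(C)C(C)(C)C)cc1)CC2=O | intermediate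
18 | ortho-dienone: (2S)-6-(2-methylbut-3-en-2-yl)-7-methoxy-2-aryl-2,3-dihydro-6H-chromene-4,5-dione (C-6 epimers) | C=CC(C)(C)C1C(OC)=CC2=C(C1=O)C(=O)C[C@@H](c1ccc(O[Si](C)(C)C(C)(C)C)cc1)O2 | intermediate (not isolated)
19 | para-dienone: (2S)-7-methoxy-8-(3-methylbut-2-enyl)-2-aryl-2,3-dihydro-8H-chromene-4,5-dione (C-8 epimers) | CC(C)=CCC1C(OC)=CC(=O)C2=C1O[C@H](c1ccc(O[Si](C)(C)C(C)(C)C)cc1)CC2=O | intermediate (not isolated)
20 | (2S)-2-[4-(tert-butyldimethylsilyloxy)phenyl]-5-hydroxy-7-methoxy-8-(3-methylbut-2-enyl)chroman-4-one | COc1cc(O)c2c(c1CC=C(C)C)O[C@H](c1ccc(O[Si](C)(C)C(C)(C)C)cc1)CC2=O | intermediate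
21 | Mundulea flavanone B, (2S)-5-hydroxy-2-(4-hydroxyphenyl)-7-methoxy-8-(3-methylbut-2-enyl)chroman-4-one | COc1cc(O)c2c(c1CC=C(C)C)O[C@H](c1ccc(O)cc1)CC2=O | target

**Step count and risks**

Total step count: 11. Longest linear sequence: 9 steps (steps 3 to 11, from 6 to 21); the aryne precursor 5 is made in 2 steps (steps 1 and 2) and joins at step 6.

Steps most likely to fail:

Step 6 (proposed new method). What may go wrong: the aryl anion is protonated before it reaches the amide; the anion takes a proton from C-3 and the aryloxide is then lost by β-elimination; the alkoxide undergoes reversible retro-aldol cleavage and C-2 erodes; or the released base opens ring C of the product. Fallback with known chemistry, which closes the same carbonyl–aryl bond by a Parham cyclization: it sets out from 7 and 2. Keto ester 7 is reduced with the enantiomeric catalyst RuCl[(R,R)-TsDPEN](p-cymene) to ethyl (R)-3-[4-(benzyloxy)phenyl]-3-hydroxypropanoate F1, which is converted as in step 5 into (R)-3-[4-(benzyloxy)phenyl]-3-hydroxy-N-methoxy-N-methylpropanamide F2. Mitsunobu etherification of F2 with bromophenol 2 (PPh3, DIAD, toluene, 0 °C) should give, with inversion, (S)-3-[4-(benzyloxy)phenyl]-3-(2-bromo-3,5-dimethoxyphenoxy)-N-methoxy-N-methylpropanamide F3. Bromine–lithium exchange (n-BuLi, THF, −100 °C) and attack of the aryllithium on the amide, followed by acidic quench, lead back to the route at 14.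

Step 10. What may go wrong: the ortho-dienone enolizes before the Cope shift, so that the 1,1-dimethylallyl group stays at C-6, or the Lewis acid opens ring C. Fallback by cross-coupling, setting out from 14: iodination (NIS, cat. CF3CO2H, MeCN), which in 5,7-dimethoxyflavonoids takes place at C-8, should give (2S)-4'-(benzyloxy)-8-iodo-5,7-dimethoxyflavanone F4. Treatment with BCl3 and C6HMe5 as in step 7 gives (2S)-5,4'-dihydroxy-8-iodo-7-methoxyflavanone F5. Stille coupling of F5 with tributyl(3-methylbut-2-enyl)stannane (Pd(PPh3)4, DMF, 80 °C) joins the route again at the target 21.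

Step 7. What may go wrong: Lewis-acid ionization of the benzylic C-2–O-1 bond with loss of configuration, cleavage of the 7-methoxy group as well, or C-benzylation of ring A. Fallback without Lewis-acid ether cleavage, setting out from 9: ring A is brought in with benzyl ethers. Commercial 3,5-bis(benzyloxy)phenol is brominated as in step 1 to 3,5-bis(benzyloxy)-2-bromophenol F6 and converted as in step 2 into 3,5-bis(benzyloxy)-2-(trimethylsilyl)phenyl trifluoromethanesulfonate F7. Reaction of F7 with 9 under the conditions of step 6 should give (2S)-5,7,4'-tris(benzyloxy)flavanone F8. Hydrogenolysis (H2, Pd/C, EtOAc) gives (2S)-naringenin F9, and one equivalent of Me3SiCHN2 (MeOH/toluene, 0 °C) methylates the most acidic 7-OH, which returns to the route at 15.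

**Further compounds**

F1 | step 6 | ethyl (R)-3-[4-(benzyloxy)phenyl]-3-hydroxypropanoate | CCOC(=O)C[C@@H](O)c1ccc(OCc2ccccc2)cc1
F2 | step 6 | (R)-3-[4-(benzyloxy)phenyl]-3-hydroxy-N-methoxy-N-methylpropanamide | CON(C)C(=O)C[C@@H](O)c1ccc(OCc2ccccc2)cc1
F3 | step 6 | (S)-3-[4-(benzyloxy)phenyl]-3-(2-bromo-3,5-dimethoxyphenoxy)-N-methoxy-N-methylpropanamide | COc1cc(OC)c(Br)c(c1)O[C@H](c1ccc(OCc2ccccc2)cc1)CC(=O)N(C)OC
F4 | step 10 | (2S)-4'-(benzyloxy)-8-iodo-5,7-dimethoxyflavanone | COc1cc(OC)c2c(c1I)O[C@H](c1ccc(OCc3ccccc3)cc1)CC2=O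
F5 | step 10 | (2S)-5,4'-dihydroxy-8-iodo-7-methoxyflavanone | COc1cc(O)c2c(c1I)O[C@H](c1ccc(O)cc1)CC2=O
F6 | step 7 | 3,5-bis(benzyloxy)-2-bromophenol | Oc1cc(OCc2ccccc2)cc(OCc2ccccc2)c1Br
F7 | step 7 | 3,5-bis(benzyloxy)-2-(trimethylsilyl)phenyl trifluoromethanesulfonate | C[Si](C)(C)c1c(OCc2ccccc2)cc(OCc2ccccc2)cc1OS(=O)(=O)C(F)(F)F
F8 | step 7 | (2S)-5,7,4'-tris(benzyloxy)flavanone | C(Oc1cc(OCc2ccccc2)c2c(c1)O[C@H](c1ccc(OCc3ccccc3)cc1)CC2=O)c1ccccc1
F9 | step 7 | (2S)-naringenin | Oc1cc(O)c2c(c1)O[C@H](c1ccc(O)cc1)CC2=O
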